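**Retrosynthetic overview**
- C7–C8 is disconnected last: a ring-closing reductive alkyne–aldehyde coupling closes the 14-membered carbocycle and creates the 7-hydroxy-8(19)-methylene unit.
- C1–C14 and the cis α-methylene-γ-lactone come from an intermolecular aqueous indium Barbier allylation/lactonisation of a West α-hydroxy aldehyde (C8–C14) with an East (Z)-2-(bromomethyl)enoate (C1–C7, C15–C17); the 3,4-epoxide is then added by Shi epoxidation.
- West: an achiral enynal is reduced by organocatalytic iminium transfer hydrogenation (sets C12, the first stereocentre), then α-oxygenated by proline enamine catalysis (sets C13).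
- East: a silylated pentynol undergoes carboalumination/oxirane opening (E-olefin), then vinylalumination to a Baylis–Hillman-type alcohol and conversion to the allylic bromide.
- Ring order: γ-lactone, then oxirane, then the 14-membered carbocycle.

Assumption: the SMILES is read as absolute configuration 1S,3R,4R,7S,12S,13R,14R in cembrane numbering (C1 lactone β-carbon, C14 lactone O-carbon, C13 CHOAc, C12 CHMe, C8 C(=CH2), C7 CHOH, C3/C4 epoxide), with a cis-fused lactone and an E-olefin-derived epoxide; compounds 1, 8, 9 and 14 are taken as commercial.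

**Step 1**
Reactants: 1 hepta-1,6-diyne
Product: 3 (2E)-3-methyloct-2-en-7-yn-1-ol, via alkenylalane 2 (not isolated)
Conditions: 1 (3 equiv), Me3Al (1 equiv), Cp2ZrCl2 (0.2 equiv), CH2Cl2, 0 °C→rt; then (CH2O)n, THF, 0 °C→rt; Rochelle salt work-up, excess 1 recovered by distillation
Reagents that add atoms: trimethylaluminium, C[Al](C)C; formaldehyde (from paraformaldehyde), C=O
Why: Zr-catalysed syn-carboalumination (Negishi) puts Me on the internal and Al on the terminal alkyne carbon, so the E-trisubstituted olefin is fixed and the alkenyl–Al bond adds to formaldehyde with retention; excess diyne keeps the reaction at mono-addition.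

**Step 2**
Reactants: 3 (2E)-3-methyloct-2-en-7-yn-1-ol
Product: 4 (2E)-3-methyloct-2-en-7-ynal
Conditions: MnO2 (10 equiv), CH2Cl2, rt
Reagents that add atoms: none
Why: MnO2 oxidises the allylic alcohol selectively to the enal without E/Z scrambling and leaves the alkyne alone.

**Step 3**
Reactants: 4 (2E)-3-methyloct-2-en-7-ynal
Product: 5 (3S)-3-methyloct-7-ynal
Conditions: Hantzsch ester (1.1 equiv), morpholinium (S)-TRIP phosphate (20 mol%; the enantiomer that reduces geranial to (S)-citronellal), dioxane, 50 °C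
Reagents that add atoms: none
Why: Organocatalytic iminium transfer hydrogenation (asymmetric counteranion-directed catalysis): hydride from the Hantzsch ester adds to the β-carbon of the morpholinium iminium ion inside the chiral phosphate ion pair, setting 12S as the first stereocentre (about 90% ee expected by analogy with geranial to citronellal).

**Step 4**
Reactants: 5 (3S)-3-methyloct-7-ynal
Product: 7 (2R,3S)-2-hydroxy-3-methyloct-7-ynal, via aminoxy aldehyde 6 (not isolated)
Conditions: L-proline (20 mol%), PhNO (1.0 equiv), CHCl3, 4 °C; then CuSO4·5H2O (30 mol%), MeOH, 0 °C; 7 used at once as its hemiacetal dimer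
Reagents that add atoms: nitrosobenzene, O=Nc1ccccc1
Why: Proline enamine catalysis (O-nitroso aldol, α-aminoxylation) sets 13R under catalyst control (L-proline gives 2R with simple aldehydes) whatever the C12 configuration, and Cu(II)-catalysed N–O scission (2 RONHPh → 2 ROH + azobenzene) frees the α-hydroxy aldehyde.

**Step 5**
Reactants: 8 tert-butyldimethyl(pent-4-yn-1-yloxy)silane; 9 oxirane
Product: 12 (3E)-7-[(tert-butyldimethylsilyl)oxy]-4-methylhept-3-en-1-ol, via alkenylalane 10 (not isolated), via lithium alanate 11 (not isolated)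
Conditions: Me3Al (2 equiv), Cp2ZrCl2 (0.25 equiv), CH2Cl2, rt; n-BuLi, hexane/THF, −78→0 °C; 9 (3 equiv), 0 °C→rt
Reagents that add atoms: trimethylaluminium, C[Al](C)C
Why: Negishi carboalumination fixes the E-trisubstituted C3=C4 olefin, and the alkenyl group of the ate complex opens oxirane with retention of geometry to give the homoallylic alcohol.

**Step 6**
Reactants: 12 (3E)-7-[(tert-butyldimethylsilyl)oxy]-4-methylhept-3-en-1-ol
Product: 13 (3E)-7-[(tert-butyldimethylsilyl)oxy]-4-methylhept-3-enal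
Conditions: Dess–Martin periodinane (1.2 equiv), CH2Cl2, 0 °C→rt; crude aldehyde used immediately
Reagents that add atoms: none
Why: Dess–Martin oxidation is mild and non-basic, so the β,γ-unsaturated aldehyde is not pulled into conjugation.

**Step 7**
Reactants: 13 (3E)-7-[(tert-butyldimethylsilyl)oxy]-4-methylhept-3-enal; 14 methyl propiolate
Product: 16 methyl (5E)-9-[(tert-butyldimethylsilyl)oxy]-3-hydroxy-6-methyl-2-methylidenenon-5-enoate (racemic at C3), via vinylalane 15 (not isolated)
Conditions: 14 (1.5 equiv), DIBAL-H (1.5 equiv), NMO (1.5 equiv), THF, 0 °C; then 13, 0 °C→rt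
Reagents that add atoms: none
Why: Vinylalumination: hydroalumination of the propiolate gives an α-aluminio acrylate that adds 1,2 to the aldehyde quickly under non-basic conditions, giving the Baylis–Hillman-type alcohol without isomerising the skipped olefin; the carbinol centre is lost in step 8.

**Step 8**
Reactants: 16 methyl (5E)-9-[(tert-butyldimethylsilyl)oxy]-3-hydroxy-6-methyl-2-methylidenenon-5-enoate
Product: 17 methyl (2Z,5E)-2-(bromomethyl)-9-[(tert-butyldimethylsilyl)oxy]-6-methylnona-2,5-dienoate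
Conditions: NBS (1.3 equiv), Me2S (1.5 equiv), CH2Cl2, 0 °C→rt
Reagents that add atoms: N-bromosuccinimide, O=C1CCC(=O)N1Br
Why: Corey–Kim-type activation gives an alkoxysulfonium that bromide displaces in SN2' fashion with allylic transposition, delivering the thermodynamically preferred (Z)-2-(bromomethyl)enoate; the silyl ether and isolated olefin are untouched.

**Step 9**
Reactants: 17 methyl (2Z,5E)-2-(bromomethyl)-9-[(tert-butyldimethylsilyl)oxy]-6-methylnona-2,5-dienoate; 7 (2R,3S)-2-hydroxy-3-methyloct-7-ynal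
Product: 19 (4S,5R)-4-[(2E)-6-hydroxy-3-methylhex-2-en-1-yl]-5-[(1R,2S)-1-hydroxy-2-methylhept-6-yn-1-yl]-3-methylideneoxolan-2-one, via hydroxy ester 18 (not isolated)
Conditions: In powder (1.5 equiv), 7 (1.3 equiv), THF/H2O (1:1), rt; then 1 M HCl, rt
Reagents that add atoms: none
Why: Aqueous indium Barbier allylation/lactonisation: indium chelates the aldehyde and the free 13-OH (Cram chelate) so the γ-carbon of the (Z)-allylindium attacks to give the 13,14-syn diol (14R) through a chair transition state that gives the 1,14-syn adduct (1S, cis lactone), and acid then closes the γ-lactone and removes the TBS group.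

**Step 10**
Reactants: 19 (4S,5R)-4-[(2E)-6-hydroxy-3-methylhex-2-en-1-yl]-5-[(1R,2S)-1-hydroxy-2-methylhept-6-yn-1-yl]-3-methylideneoxolan-2-one
Product: 20 (4S,5R)-5-[(1R,2S)-1-hydroxy-2-methylhept-6-yn-1-yl]-4-{[(2R,3R)-3-(3-hydroxypropyl)-3-methyloxiran-2-yl]methyl}-3-methylideneoxolan-2-one
Conditions: D-fructose-derived Shi ketone (30 mol%), Oxone, K2CO3, Bu4NHSO4, MeCN/DMM/aq. borate buffer (pH 10.5), 0 °C
Reagents that add atoms: Oxone (potassium peroxymonosulfate), [K+].[O-]S(=O)(=O)OO
Why: Shi epoxidation (chiral dioxirane, spiro transition state) delivers oxygen to one face of the electron-rich E-trisubstituted olefin to give the (3R,4R)-epoxide under catalyst control, while the electron-poor methylene lactone and the alkyne do not react and the basic medium spares the epoxy alcohol.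

**Step 11**
Reactants: 20 (4S,5R)-5-[(1R,2S)-1-hydroxy-2-methylhept-6-yn-1-yl]-4-{[(2R,3R)-3-(3-hydroxypropyl)-3-methyloxiran-2-yl]methyl}-3-methylideneoxolan-2-one
Product: 21 3-[(2R,3R)-3-{[(2R,3S)-2-[(1R,2S)-1-hydroxy-2-methylhept-6-yn-1-yl]-4-methylidene-5-oxooxolan-3-yl]methyl}-2-methyloxiran-2-yl]propanal
Conditions: TEMPO (10 mol%), PhI(OAc)2 (1.1 equiv), CH2Cl2, 0 °C, short reaction time
Reagents that add atoms: none
Why: Oxoammonium (TEMPO) oxidation is selective for the unhindered primary alcohol over the hindered secondary 13-OH, and the cold, short reaction converts the epoxy alcohol to the aldehyde before acid-promoted tetrahydrofuran formation can compete.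

**Step 12**
Reactants: 21 3-[(2R,3R)-3-{[(2R,3S)-2-[(1R,2S)-1-hydroxy-2-methylhept-6-yn-1-yl]-4-methylidene-5-oxooxolan-3-yl]methyl}-2-methyloxiran-2-yl]propanal
Product: 22 (1R,2S)-2-methyl-1-[(2R,3S)-4-methylidene-3-{[(2R,3R)-3-methyl-3-(3-oxopropyl)oxiran-2-yl]methyl}-5-oxooxolan-2-yl]hept-6-yn-1-yl acetate
Conditions: Ac2O, pyridine, DMAP (cat.), CH2Cl2, 0 °C
Reagents that add atoms: acetic anhydride, CC(=O)OC(C)=O
Why: DMAP-catalysed acylation of the only remaining hydroxyl installs the 13-acetate with retention; aldehyde, epoxide, lactone and alkyne are inert.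

**Step 13**
Reactants: 22 (1R,2S)-2-methyl-1-[(2R,3S)-4-methylidene-3-{[(2R,3R)-3-methyl-3-(3-oxopropyl)oxiran-2-yl]methyl}-5-oxooxolan-2-yl]hept-6-yn-1-yl acetate
Product: 23 (1S,3R,4R,7S,12S,13R,14R)-13-acetoxy-3,4-epoxy-7-hydroxycembra-8(19),15(17)-dien-16,14-olide (target)
Conditions: CrCl2 (6 equiv), NiCl2 (10 mol%), PPh3 (20 mol%), H2O (2 equiv), chiral oxazoline–sulfonamide ligand (7S-selective enantiomer) with Et3N (both recovered), DMF, rt, 2 mM by syringe pump; buffered (pH 8) work-up
Reagents that add atoms: none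
Why: Proposed new method: a ring-closing, ligand-controlled Cr(II)/Ni hydrometalative coupling of a terminal alkyne with a tethered aldehyde, in which Ni(0) (from NiCl2/CrCl2/PPh3) and water give a Ni–H that adds Markovnikov to the alkyne, the 1-substituted vinylnickel transmetalates to Cr(III), and the ligated, oxophilic alkenylchromium adds only to the aldehyde to close the 14-membered ring with the 8(19)-methylene in place while the sulfonamide ligand selects the aldehyde face that gives 7S; the closest known reactions are the intermolecular CrCl2/cat. NiCl2/H2O reductive coupling of terminal alkynes with aldehydes to 2-substituted allylic alcohols and ligand-controlled Nozaki–Hiyama–Kishi macrocyclisations of 2-haloalkenes, neither shown as a ring-closing, ligand-controlled alkyne version.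

**Compound list**
1 | hepta-1,6-diyne | C#CCCCC#C | starting material
2 | [(1E)-2-methylhept-1-en-6-yn-1-yl]dimethylalane | C#CCCC/C(C)=C/[Al](C)C | intermediate (not isolated)
3 | (2E)-3-methyloct-2-en-7-yn-1-ol | C#CCCC/C(C)=C/CO | intermediate
4 | (2E)-3-methyloct-2-en-7-ynal | C#CCCC/C(C)=C/C=O | intermediate
5 | (3S)-3-methyloct-7-ynal | C#CCCC[C@H](C)CC=O | intermediate
6 | (2R,3S)-3-methyl-2-[(phenylamino)oxy]oct-7-ynal | C#CCCC[C@H](C)[C@@H](ONc1ccccc1)C=O | intermediate (not isolated)
7 | (2R,3S)-2-hydroxy-3-methyloct-7-ynal | C#CCCC[C@H](C)[C@@H](O)C=O | intermediate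
8 | tert-butyldimethyl(pent-4-yn-1-yloxy)silane | C#CCCCO[Si](C)(C)C(C)(C)C | starting material
9 | oxirane | C1CO1 | starting material
10 | {(1E)-5-[(tert-butyldimethylsilyl)oxy]-2-methylpent-1-en-1-yl}dimethylalane | CC(C)(C)[Si](C)(C)OCCC/C(C)=C/[Al](C)C | intermediate (not isolated)
11 | lithium butyl{(1E)-5-[(tert-butyldimethylsilyl)oxy]-2-methylpent-1-en-1-yl}dimethylaluminate | [Li+].CCCC[Al-](C)(C)/C=C(\C)CCCO[Si](C)(C)C(C)(C)C | intermediate (not isolated)
12 | (3E)-7-[(tert-butyldimethylsilyl)oxy]-4-methylhept-3-en-1-ol | OCC/C=C(\C)CCCO[Si](C)(C)C(C)(C)C | intermediate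
13 | (3E)-7-[(tert-butyldimethylsilyl)oxy]-4-methylhept-3-enal | O=CC/C=C(\C)CCCO[Si](C)(C)C(C)(C)C | intermediate
14 | methyl propiolate | C#CC(=O)OC | starting material
15 | [1-(methoxycarbonyl)ethenyl]bis(2-methylpropyl)alane | C=C(C(=O)OC)[Al](CC(C)C)CC(C)C | intermediate (not isolated)
16 | methyl (5E)-9-[(tert-butyldimethylsilyl)oxy]-3-hydroxy-6-methyl-2-methylidenenon-5-enoate (racemic at C3) | C=C(C(=O)OC)C(O)C/C=C(\C)CCCO[Si](C)(C)C(C)(C)C | intermediate
17 | methyl (2Z,5E)-2-(bromomethyl)-9-[(tert-butyldimethylsilyl)oxy]-6-methylnona-2,5-dienoate | COC(=O)/C(CBr)=C/C/C=C(\C)CCCO[Si](C)(C)C(C)(C)C | intermediate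
18 | methyl (3S,4R,5R,6S)-3-{(2E)-6-[(tert-butyldimethylsilyl)oxy]-3-methylhex-2-en-1-yl}-4,5-dihydroxy-6-methyl-2-methylideneundec-10-ynoate | C#CCCC[C@H](C)[C@@H](O)[C@H](O)[C@H](C(=C)C(=O)OC)C/C=C(\C)CCCO[Si](C)(C)C(C)(C)C | intermediate (not isolated)
19 | (4S,5R)-4-[(2E)-6-hydroxy-3-methylhex-2-en-1-yl]-5-[(1R,2S)-1-hydroxy-2-methylhept-6-yn-1-yl]-3-methylideneoxolan-2-one | C#CCCC[C@H](C)[C@@H](O)[C@@H]1OC(=O)C(=C)[C@@H]1C/C=C(\C)CCCO | intermediate
20 | (4S,5R)-5-[(1R,2S)-1-hydroxy-2-methylhept-6-yn-1-yl]-4-{[(2R,3R)-3-(3-hydroxypropyl)-3-methyloxiran-2-yl]methyl}-3-methylideneoxolan-2-one | C#CCCC[C@H](C)[C@@H](O)[C@@H]1OC(=O)C(=C)[C@@H]1C[C@H]1O[C@]1(C)CCCO | intermediate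
21 | 3-[(2R,3R)-3-{[(2R,3S)-2-[(1R,2S)-1-hydroxy-2-methylhept-6-yn-1-yl]-4-methylidene-5-oxooxolan-3-yl]methyl}-2-methyloxiran-2-yl]propanal | C#CCCC[C@H](C)[C@@H](O)[C@@H]1OC(=O)C(=C)[C@@H]1C[C@H]1O[C@]1(C)CCC=O | intermediate
22 | (1R,2S)-2-methyl-1-[(2R,3S)-4-methylidene-3-{[(2R,3R)-3-methyl-3-(3-oxopropyl)oxiran-2-yl]methyl}-5-oxooxolan-2-yl]hept-6-yn-1-yl acetate | C#CCCC[C@H](C)[C@@H](OC(C)=O)[C@@H]1OC(=O)C(=C)[C@@H]1C[C@H]1O[C@]1(C)CCC=O | intermediate
23 | (1S,3R,4R,7S,12S,13R,14R)-13-acetoxy-3,4-epoxy-7-hydroxycembra-8(19),15(17)-dien-16,14-olide | C=C1CCC[C@H](C)[C@@H](OC(C)=O)[C@@H]2OC(=O)C(=C)[C@@H]2C[C@H]2O[C@]2(C)CC[C@@H]1O | target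

**Step count and risks**

Total: 13 steps (steps 1–4 West, 5–8 East, 9–13 after union). Longest linear sequence: 9 steps (steps 1–4 then 9–13, or 5–8 then 9–13).

Step 13 (the proposed new ring closure) is the most likely to fail. The Ni–H or Cr(II) may attack the α-methylene lactone, the Cr(III) alkoxide may open the nearby epoxide, and the ligand control at C7 is untested for an alkyne. The fallback uses only known chemistry, sets out from 20 and comes back at 23. Ru-catalysed Markovnikov hydrosilylation of the alkyne ([Cp*Ru(MeCN)3]PF6, Et3SiH) gives (4S,5R)-5-[(1R,2S)-1-hydroxy-2-methyl-6-(triethylsilyl)hept-6-en-1-yl]-4-{[(2R,3R)-3-(3-hydroxypropyl)-3-methyloxiran-2-yl]methyl}-3-methylideneoxolan-2-one F1. Buffered iododesilylation (NIS, 2,6-lutidine, MeCN) gives the corresponding 2-iodoalkene diol F2. TEMPO/PhI(OAc)2 then gives the iodo aldehyde F3, and Ac2O/pyridine gives the iodo aldehyde acetate F4. A ligand-controlled Nozaki–Hiyama–Kishi macrocyclisation (CrCl2, cat. NiCl2, sulfonamide ligand, high dilution), which tolerates enoates, closes F4 to 23.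

Step 9 is the second risk. The chelation-controlled syn,syn outcome has not been shown on this β-branched hydroxy aldehyde, and 7 is labile. The fallback sets out from 5 and 17 and comes back at 19. Aldehyde 5 is converted into 6 in DMSO (L-proline, PhNO), and 17, indium powder and NaI are added to the same flask (the known tandem aminoxylation/indium allylation), where the N-aryl aminoxy group can act as the chelating group. This gives methyl (3S,4R,5R,6S)-3-{(2E)-6-[(tert-butyldimethylsilyl)oxy]-3-methylhex-2-en-1-yl}-4-hydroxy-6-methyl-2-methylidene-5-[(phenylamino)oxy]undec-10-ynoate F7. Dilute acid lactonises and desilylates it to (4S,5R)-4-[(2E)-6-hydroxy-3-methylhex-2-en-1-yl]-5-{(1R,2S)-2-methyl-1-[(phenylamino)oxy]hept-6-yn-1-yl}-3-methylideneoxolan-2-one F8. CuSO4/MeOH then cleaves the N–O bond to give 19.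

Step 4 is the third risk. N–O cleavage on a free aldehyde may cause epimerisation at C13 or α-ketol isomerisation, and the hydroxy aldehyde dimer is hard to purify. The fallback sets out from 5 and comes back at 7. The aminoxylation is run as before, and crude 6 is trapped with HC(OMe)3/PPTS/MeOH as N-{[(2R,3S)-1,1-dimethoxy-3-methyloct-7-yn-2-yl]oxy}aniline F5. CuSO4/MeOH cleaves the N–O bond to the stable, purifiable (2R,3S)-1,1-dimethoxy-3-methyloct-7-yn-2-ol F6. Mild aqueous acid just before the indium step releases 7.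

**Further compounds**
F1 | step 13 | (4S,5R)-5-[(1R,2S)-1-hydroxy-2-methyl-6-(triethylsilyl)hept-6-en-1-yl]-4-{[(2R,3R)-3-(3-hydroxypropyl)-3-methyloxiran-2-yl]methyl}-3-methylideneoxolan-2-one | C=C([Si](CC)(CC)CC)CCC[C@H](C)[C@@H](O)[C@@H]1OC(=O)C(=C)[C@@H]1C[C@H]1O[C@]1(C)CCCO
F2 | step 13 | (4S,5R)-5-[(1R,2S)-1-hydroxy-6-iodo-2-methylhept-6-en-1-yl]-4-{[(2R,3R)-3-(3-hydroxypropyl)-3-methyloxiran-2-yl]methyl}-3-methylideneoxolan-2-one | C=C(I)CCC[C@H](C)[C@@H](O)[C@@H]1OC(=O)C(=C)[C@@H]1C[C@H]1O[C@]1(C)CCCO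
F3 | step 13 | 3-[(2R,3R)-3-{[(2R,3S)-2-[(1R,2S)-1-hydroxy-6-iodo-2-methylhept-6-en-1-yl]-4-methylidene-5-oxooxolan-3-yl]methyl}-2-methyloxiran-2-yl]propanal | C=C(I)CCC[C@H](C)[C@@H](O)[C@@H]1OC(=O)C(=C)[C@@H]1C[C@H]1O[C@]1(C)CCC=O
F4 | step 13 | (1R,2S)-6-iodo-2-methyl-1-[(2R,3S)-4-methylidene-3-{[(2R,3R)-3-methyl-3-(3-oxopropyl)oxiran-2-yl]methyl}-5-oxooxolan-2-yl]hept-6-en-1-yl acetate | C=C(I)CCC[C@H](C)[C@@H](OC(C)=O)[C@@H]1OC(=O)C(=C)[C@@H]1C[C@H]1O[C@]1(C)CCC=O
F5 | step 4 | N-{[(2R,3S)-1,1-dimethoxy-3-methyloct-7-yn-2-yl]oxy}aniline | C#CCCC[C@H](C)[C@@H](ONc1ccccc1)C(OC)OC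
F6 | step 4 | (2R,3S)-1,1-dimethoxy-3-methyloct-7-yn-2-ol | C#CCCC[C@H](C)[C@@H](O)C(OC)OC
F7 | step 9 | methyl (3S,4R,5R,6S)-3-{(2E)-6-[(tert-butyldimethylsilyl)oxy]-3-methylhex-2-en-1-yl}-4-hydroxy-6-methyl-2-methylidene-5-[(phenylamino)oxy]undec-10-ynoate | C#CCCC[C@H](C)[C@@H](ONc1ccccc1)[C@H](O)[C@H](C(=C)C(=O)OC)C/C=C(\C)CCCO[Si](C)(C)C(C)(C)C
F8 | step 9 | (4S,5R)-4-[(2E)-6-hydroxy-3-methylhex-2-en-1-yl]-5-{(1R,2S)-2-methyl-1-[(phenylamino)oxy]hept-6-yn-1-yl}-3-methylideneoxolan-2-one | C#CCCC[C@H](C)[C@@H](ONc1ccccc1)[C@@H]1OC(=O)C(=C)[C@@H]1C/C=C(\C)CCCO
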